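The ratio I started from was the constant of reagent with free catalyst over the constant of free catalyst with target, 9.24, which I call the turnovers per death: the rounds a catalyst makes for each catalyst lost while reagent and target stand equal, a partition ratio. What I needed was the target left in each flask.

    reagent + free catalyst → catalyst intermediate A (k1 = 0.61 M⁻¹ s⁻¹)
    substrate + catalyst intermediate A → catalyst intermediate B (k2 = 0.59 M⁻¹ s⁻¹)
    catalyst intermediate B ⇌ catalyst intermediate C (K3 = 1.8, k3 = 1.0 s⁻¹)
    free catalyst + target → spent catalyst (k4 = 0.066 M⁻¹ s⁻¹)
    substrate + target → side product (k5 = 0.0045 M⁻¹ s⁻¹)
    catalyst intermediate C → free catalyst + target (k6 = 1.2 s⁻¹)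

the same everywhere: substrate 2.0 M; reagent 0.950 equiv; time 4.0 min

| run | free catalyst |
|---|---|
| elm | 4 mol% |
| alder | 8 mol% |
| cedar | 15 mol% |
| birch | 30 mol% |

* amount of target at the end, in percent of the substrate charged for elm, alder, cedar, birch, in this order
* the course of these numbers from the first flask to the last (hardly changes / falls, then rises / rises, then falls / rises all the way / falls all the way)

In elm, catalyst intermediate A lasts 0.59 s against substrate, far shorter than the 2.2 min of target against free catalyst, so I treated each return to free catalyst as a fresh choice between reagent and target. With x the fraction of reagent used and target made equal to reagent used, catalyst lost per target made is c(target)/(w·c(reagent)), which sums to: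

c(spent catalyst) = (c(reagent at start)/w)·[−x − ln(1 − x)]

Setting this equal to the catalyst charged, with g = w·c(free catalyst at start)/c(reagent at start), gives the point where the catalyst stops, which I solved by repeating:

x = 1 − exp(−(g + x))

For elm:

g = 0.389, x = 0.647, target made = 61.4 % of the substrate

Each dead catalyst holds one target. Substrate and target then react by the slow side step, and I ran that over the whole time, crudely, from a = c(substrate) and p = c(target):

a = 0.771 M, p = 1.15 M
c(substrate)/c(target) at the end = (a/p)·exp(−0.0045 M⁻¹ s⁻¹·(p − a)·4.0 min) = 0.447
target lost = 0.467 M, target left = 34.1 %

The weak link was that first line, which let the catalyst face target that never wore away, although by this reckoning 38.0 % of it went. I took half of that loss as falling within the catalyst's life, which raises w, and went round again for elm: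

w = 11.4, g = 0.480, x = 0.690
target lost = 0.444 M, target left = 39.4 %

For cedar and birch I kept the plain w:

cedar: x = 0.906, target lost = 0.210 M, target left = 60.6 %
birch: x = 0.980, target lost = 0.101 M, target left = 58.0 %

By this reckoning cedar and birch each lost less to the side step than elm did on the first pass, so I let the plain w stand for them. I did not reckon alder, but these figures already rise and then fall.

The forecast gave 40 %, 53 %, 61 % and 55 %, a course that rises, then falls, on the ground that at the top loading the leftover catalyst “destroys one target each”. My birch figure stood higher than its 55 %.

The flasks gave 40.4 %, 55.5 %, 64.8 % and 59.3 %, and the course rises, then falls.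

At 4.00 min, elm still had free catalyst going to reagent 6.5 times as fast as to target, which is what w times the readings of reagent over target gives, 6.51, with 95.2 % of its catalyst spent. In birch at 4.00 min, with reagent at 0.53 % of its charge and target at 59.3 %, the same product stood at 0.0781, so free catalyst went faster to target than to reagent, and spent catalyst stood at 99.4 %.

(The constants are those of an exercise; the result is computed.)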